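## The problem

Target **13** is (1R,3R,5R,7S,9S)-3-acetyl-4,4,7-trimethyl-9-(3-methylbut-2-en-1-yl)-9-(2-methylpropanoyl)tricyclo[5.3.1.0^{1,5}]undecane-8,10,11-trione. Atom labels follow the SMILES: acetyl C-1/C-2; ring A = C-3, C-4, C-5, C-9, C-10 (CMe2); ring B = C-5, C-6 (C=O), C-7 (C–Me), C-8, C-9; ring C = C-5, C-6, C-7, C-11 (C=O), C-12, C-13 (C=O).

Rings B and C form a bicyclo[3.2.1]octane-2,4,8-trione with quaternary bridgeheads C-5 and C-7, and ring A is fused on the C-5–C-9 bond, so C-5 lies in all three rings. There are five stereocenters: C-3 (R), C-5 (R), C-7 (S), C-9 (R) and C-12 (S). C-5, C-7 and C-9 are locked to one another by the bridge, so the open questions are C-3 against the core (acetyl cis to C-6 and C-8 on ring A), C-12 (prenyl on the face of ring C that looks at C-6) and the absolute sense. C-12 carries three carbonyl neighbours and an allyl group; this non-enolisable β-triketone is prone to retro-Claisen cleavage and is best made last. C-3 is α to the acetyl ketone and can epimerise, and the prenyl alkene does not survive electrophilic oxidants, so iodine chemistry must come before prenylation.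

The feature that makes the key step possible: ring C is a phloroglucinol at the aromatic oxidation level (oxygen on C-6, C-11, C-13). C-5 and C-7 are the two ring carbons ortho to O-6 and are joined by the two-carbon bridge C-9–C-8, while C-9 is also the end of the chain C-4–C-3–C-10 from C-5. A terminal alkene C-9=C-8 on a side chain at C-5 is therefore placed for 5-exo closure onto C-5 and then closure of C-8 onto C-7. If that works, C-3 is the only stereocenter that has to be made by a catalyst.

## Retrosynthesis

**13 ⇒ 11 + 12.** Cut the C-12–CH2 bond. The enolised 2-acyl-1,3-dione **11** has one nucleophilic carbon left, C-12, and prenyl acetate **12** is the electrophile. Placing this cut last keeps the retro-Claisen-prone centre and the oxidant-sensitive alkene out of all earlier steps. The forward reaction must give C- rather than O-allylation, the linear prenyl isomer, and attack on the ring C face that looks at C-6.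

**11 ⇒ 9 (through 10).** Cut C-5–C-9 and C-7–C-8, the two bonds from the C-9–C-8 bridge to the carbons ortho to O-6. This re-aromatises ring C and opens rings A and B together, leaving the acylphloroglucinol **9** with one stereocenter (C-3) and a terminal alkene. Against the biogenetic cut (C-5–C-9 and C-3–C-10), this cut puts the only precursor stereocenter on a carbon that a catalyst can set, and it delivers the acetyl group directly. Against oxidant-triggered cycloaddition of the same precursor, iodonium activation uses the natural polarity: the ring carbon is the nucleophile and the internal alkene carbon C-9 is attacked in a 5-exo sense. A cation on the ring would be attacked by the terminal CH2 (six-membered closure onto C-5), and a C-8 radical would prefer the β-carbon C-11. The forward step has to dearomatise at C-5 and then alkylate at C-7, through spiro iodide **10**.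

**9 ⇒ 7 (through 8).** Cut the C-2–CH3 bond. The methyl ketone comes from aldehyde **7** by Grignard addition and hydride-transfer oxidation of the magnesium alkoxide of **8**. This is chosen over a conventional oxidant because the electron-rich ring must not be exposed to one.

**7 ⇒ 4 + 5 (through 6).** Cut C-3–C-4. The benzylic carbon C-4 is the exocyclic carbon of ortho-quinone methide **6**, released from sulfone **4**, and C-3 is the α-carbon of 3,3-dimethylpent-4-enal **5**. Enamine catalysis sets C-3 and brings in C-10 with its two methyl groups and the C-9=C-8 alkene in one piece.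

**4 ⇒ 3 ⇒ 1 + 2.** Sulfonylmethylation at the only free ring carbon of **3**, and Friedel–Crafts acylation of 2-methylphloroglucinol **1** with 2-methylpropanoyl chloride **2**. The acyl group is installed first because it blocks C-12 during the quinone methide step and makes C-12 the less nucleophilic partner in the key step.

## Roads not taken

**Alternative 1:** the biogenetic cut, C-5–C-9 and C-3–C-10. The precursor is the diprenylated dearomatised acylphloroglucinol 3,5-dihydroxy-6-methyl-4,6-bis(3-methylbut-2-en-1-yl)-2-(2-methylpropanoyl)cyclohexa-2,4-dien-1-one **A1**. The forward key step is an oxidative radical 5-exo/5-exo cascade (Mn(OAc)3/Cu(OAc)2) to the isopropenyl tricycle **A2**, followed by cleavage of the isopropenyl group to acetyl and prenylation of C-12. This is the route most chemists would draw first. Its weak points are structural: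
- The only stereocenter of A1 (C-7) arises by alkylation of an achiral enolate, so A1 is racemic unless a chiral catalyst is found.
- C-3 is set in a radical closure onto a prenyl group with no controlling element, so both epimers are expected.
- The acetyl group needs a further oxidative step.

The chosen plan sets C-3 by catalysis and relays it to the core.

**Alternative 2:** cut C-5–C-13 and C-7–C-11, an α,α′-annulation of a ring A/B ketone with a malonyl unit (Effenberger-type). The key intermediate is the silyl enol ether 7-acetyl-3,6,6-trimethyl-2-(trimethylsilyloxy)-cis-bicyclo[3.3.0]oct-2-ene **A3**, which with malonyl dichloride would give trione **A4**, then acylation and prenylation at C-12. A3 already holds three stereocenters that have to be built in a separate sequence, for example by intramolecular keteniminium–alkene [2+2] cycloaddition and one-carbon ring expansion. Its acetyl group competes in enol ether formation, and the double acylation has to close a strained bicyclo[3.2.1]octanetrione. The run-up is longer than the whole chosen route.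

**Alternative 3:** cut C-5–C-9 and C-11–C-8, followed by a 1,2-shift of C-8 to C-7. Wessely-type oxidation of **9** at C-7 would give ortho-quinol acetate **A5**, intramolecular Diels–Alder reaction the bicyclo[2.2.2]octenone **A6**, and a semipinacol shift with loss of acetate the skeleton of **11**. The acetoxylation creates a second stereocenter (C-7) that is not correlated with C-3, and C-5 competes as the site of oxidation. In the shift, the group antiperiplanar to acetate after the usual cycloaddition syn to the acetoxy group is the sp2 carbon C-12 and not C-8. This takes three operations for what step 5 attempts in one.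

Key step: step 5

Assumptions: **1**, **2**, **5** and **12** are bought; enolised 2-acyl-1,3-diones (**10**, **11**) are drawn as one tautomer; **7** is drawn as the open aldehyde although it should exist mainly as its 2-chromanol lactols.

## Route

Step 1
Reactants: 1 2-methylbenzene-1,3,5-triol; 2 2-methylpropanoyl chloride
Product: 3 2-methyl-1-(2,4,6-trihydroxy-3-methylphenyl)propan-1-one
Conditions: AlCl3 (3.5 equiv), PhNO2, 0 to 60 °C; aq. HCl work-up
Reagents that add atoms: none
Why: Friedel–Crafts C-acylation; the two free ring positions of 1 are equivalent and the first acyl group deactivates the ring towards a second; no stereocenter is formed.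

Step 2
Reactants: 3 2-methyl-1-(2,4,6-trihydroxy-3-methylphenyl)propan-1-one
Product: 4 2-methyl-1-{2,4,6-trihydroxy-3-methyl-5-[(4-methylbenzenesulfonyl)methyl]phenyl}propan-1-one
Conditions: (CH2O)n (1.5 equiv), sodium 4-methylbenzenesulfinate (2 equiv), HCO2H/H2O, 40 °C
Reagents that add atoms: formaldehyde (C=O); sodium 4-methylbenzenesulfinate (Cc1ccc(cc1)S(=O)[O-].[Na+])
Why: Mannich-type three-component sulfonylmethylation of an electron-rich phenol (hydroxymethylation, then capture of the quinone methide by sulfinate); only one ring carbon is free, and excess sulfinate should outrun attack by a second molecule of 3.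

Step 3
Reactants: 4 2-methyl-1-{2,4,6-trihydroxy-3-methyl-5-[(4-methylbenzenesulfonyl)methyl]phenyl}propan-1-one; 5 3,3-dimethylpent-4-enal
Product: 7 (2R)-3,3-dimethyl-2-{[2,4,6-trihydroxy-3-methyl-5-(2-methylpropanoyl)phenyl]methyl}pent-4-enal, via ortho-quinone methide 6 (not isolated)
Conditions: (R)-2-[diphenyl(trimethylsilyloxy)methyl]pyrrolidine (20 mol %), NaHCO3 (1.5 equiv), CH2Cl2, 0 °C to rt
Reagents that add atoms: none
Why: Base expels sulfinate from 4 to give 6, which is captured by the enamine of 5 (aminocatalytic α-alkylation of aldehydes with ortho-quinone methides made in situ from 2-(sulfonylmethyl)phenols); the diarylmethyl group shields one face of the E-enamine, so on the usual model the (R)-catalyst should give (R) at C-3, and ring closure of the product to its lactol should protect that centre.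

Step 4
Reactants: 7 (2R)-3,3-dimethyl-2-{[2,4,6-trihydroxy-3-methyl-5-(2-methylpropanoyl)phenyl]methyl}pent-4-enal
Product: 9 (3R)-4,4-dimethyl-3-{[2,4,6-trihydroxy-3-methyl-5-(2-methylpropanoyl)phenyl]methyl}hex-5-en-2-one, via secondary alcohol 8 (not isolated)
Conditions: MeMgBr (4.2 equiv), THF, −20 to 0 °C; then 1,1′-(azodicarbonyl)dipiperidine (1.5 equiv), rt; aq. NH4Cl
Reagents that add atoms: methylmagnesium bromide (C[Mg]Br)
Why: Grignard addition to the aldehyde form of the lactol (three equivalents are used up by the acidic OH groups, and the aryl ketone is protected as its magnesium phenoxide chelate), then Mukaiyama oxidation in which the bromomagnesium alkoxide of 8 passes hydride to the azo compound; phenoxides cannot take part, so the ring meets no oxidant, and C-3 is not touched.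

Step 5
Reactants: 9 (3R)-4,4-dimethyl-3-{[2,4,6-trihydroxy-3-methyl-5-(2-methylpropanoyl)phenyl]methyl}hex-5-en-2-one
Product: 11 (1R,3R,5R,7S)-3-acetyl-9-(1-hydroxy-2-methylpropylidene)-4,4,7-trimethyltricyclo[5.3.1.0^{1,5}]undecane-8,10,11-trione, via spiro iodide 10 (not isolated)
Conditions: I2 (1.3 equiv), KI, KHCO3 (3 equiv), THF/H2O, 0 °C, then 40 °C
Reagents that add atoms: none
Why: Proposed new method: iodonium activation of the terminal alkene is followed by 5-exo-trig attack of the phenoxide ring carbon C-5 (ipso, ortho to O-6) on C-9, an intramolecular alkylative dearomatisation that closes ring A and gives 10, whose enolised 1,3-diketone then alkylates through C-7 on the primary iodide C-8 (5-exo-tet, exo to the C-7=C-11 enol) to close ring B and the bicyclo[3.2.1]octane. The closest known reactions are C-alkylative dearomatisation of acylphloroglucinols at a substituted ring carbon, iodonium-induced carbocyclisation of enolised cyclic 1,3-diketones onto pendant alkenes under the same I2/KI/KHCO3 conditions, and 5-exo iodocyclisation at an alkene carbon next to a quaternary centre (iodolactonisation of 3,3-dimethylpent-4-enoic acid); new are the ipso attack of an aromatic acylphloroglucinol on a tethered iodonium ion and the coupling of the two closures. C-9 is set against C-3 by a chair-like transition state with the acetyl group and the developing iodomethyl group both pseudo-equatorial, which is the 1,3-cis relation of the target. C-5 is defined by which ortho carbon ends cis to the iodomethyl group; only the epimer with C-6 on that side can close onto C-7, and the spirocyclisation is expected to be reversible in the presence of iodide (the leaving group is a phenoxide and the ring re-aromatises, as in iodolactonisation under equilibrating conditions), so material should drain through the productive epimer. C-7 is then fixed by the tether, because C-8 reaches C-7 only on the face of ring C that carries C-9. The step needs C- over O-alkylation, which the soft primary iodide and the hydrogen-bonding aqueous medium should favour, and attack at C-7 rather than at the acyl-bearing C-12, which is the less nucleophilic carbon of the enolised triketone.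

Step 6
Reactants: 11 (1R,3R,5R,7S)-3-acetyl-9-(1-hydroxy-2-methylpropylidene)-4,4,7-trimethyltricyclo[5.3.1.0^{1,5}]undecane-8,10,11-trione; 12 3-methylbut-2-en-1-yl acetate
Product: 13 (1R,3R,5R,7S,9S)-3-acetyl-4,4,7-trimethyl-9-(3-methylbut-2-en-1-yl)-9-(2-methylpropanoyl)tricyclo[5.3.1.0^{1,5}]undecane-8,10,11-trione
Conditions: Pd(PPh3)4 (5 mol %), K2CO3 (1.1 equiv), THF, 40 °C
Reagents that add atoms: none
Why: Tsuji–Trost C-allylation of a 2-acyl-1,3-dione enolate; O-allyl enol ethers re-ionise under zerovalent palladium so the C-12 product should accumulate, the soft nucleophile attacks the unsubstituted end of the π-prenyl complex (linear isomer), and approach from the face of ring C that looks at the C-6 carbonyl bridge (the other face is screened by the endo hydrogens on C-8 and C-9) should give (S) at C-12.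

## Compound list

1 | 2-methylbenzene-1,3,5-triol (2-methylphloroglucinol) | Cc1c(O)cc(O)cc1O | starting material
2 | 2-methylpropanoyl chloride | CC(C)C(Cl)=O | starting material
3 | 2-methyl-1-(2,4,6-trihydroxy-3-methylphenyl)propan-1-one | CC(C)C(=O)c1c(O)cc(O)c(C)c1O | intermediate
4 | 2-methyl-1-{2,4,6-trihydroxy-3-methyl-5-[(4-methylbenzenesulfonyl)methyl]phenyl}propan-1-one | Cc1ccc(cc1)S(=O)(=O)Cc1c(O)c(C)c(O)c(C(=O)C(C)C)c1O | intermediate
5 | 3,3-dimethylpent-4-enal | O=CCC(C)(C)C=C | starting material
6 | 3,5-dihydroxy-2-methyl-6-methylidene-4-(2-methylpropanoyl)cyclohexa-2,4-dien-1-one (ortho-quinone methide) | C=C1C(=O)C(C)=C(O)C(C(=O)C(C)C)=C1O | intermediate (not isolated)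
7 | (2R)-3,3-dimethyl-2-{[2,4,6-trihydroxy-3-methyl-5-(2-methylpropanoyl)phenyl]methyl}pent-4-enal | O=C[C@H](Cc1c(O)c(C)c(O)c(C(=O)C(C)C)c1O)C(C)(C)C=C | intermediate
8 | (3R)-4,4-dimethyl-3-{[2,4,6-trihydroxy-3-methyl-5-(2-methylpropanoyl)phenyl]methyl}hex-5-en-2-ol (both C-2 epimers; present as its bromomagnesium alkoxide) | CC(O)[C@H](Cc1c(O)c(C)c(O)c(C(=O)C(C)C)c1O)C(C)(C)C=C | intermediate (not isolated)
9 | (3R)-4,4-dimethyl-3-{[2,4,6-trihydroxy-3-methyl-5-(2-methylpropanoyl)phenyl]methyl}hex-5-en-2-one | CC(=O)[C@H](Cc1c(O)c(C)c(O)c(C(=O)C(C)C)c1O)C(C)(C)C=C | intermediate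
10 | (1R,3R,5S)-3-acetyl-8,10-dihydroxy-1-(iodomethyl)-2,2,7-trimethyl-9-(2-methylpropanoyl)spiro[4.5]deca-7,9-dien-6-one | CC(=O)[C@@H]1C[C@]2(C(=O)C(C)=C(O)C(C(=O)C(C)C)=C2O)[C@H](CI)C1(C)C | intermediate (not isolated)
11 | (1R,3R,5R,7S)-3-acetyl-9-(1-hydroxy-2-methylpropylidene)-4,4,7-trimethyltricyclo[5.3.1.0^{1,5}]undecane-8,10,11-trione | CC(=O)[C@@H]1C[C@]23C(=O)[C@](C)(C[C@@H]2C1(C)C)C(=O)C(=C(O)C(C)C)C3=O | intermediate
12 | 3-methylbut-2-en-1-yl acetate (prenyl acetate) | CC(C)=CCOC(C)=O | starting material
13 | (1R,3R,5R,7S,9S)-3-acetyl-4,4,7-trimethyl-9-(3-methylbut-2-en-1-yl)-9-(2-methylpropanoyl)tricyclo[5.3.1.0^{1,5}]undecane-8,10,11-trione | CC(=O)[C@@H]1C[C@]23C(=O)[C@](C)(C[C@@H]2C1(C)C)C(=O)[C@](CC=C(C)C)(C(=O)C(C)C)C3=O | target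

## Step count and least certain steps

Total: 6 steps. Longest linear sequence: 6 steps (1 → 3 → 4 → 7 → 9 → 11 → 13).

**Step 5 (key step, proposed new method).** Three things are most likely to go wrong:
- The spirocyclisation may not equilibrate. There would then be no control over which ortho carbon (C-6 or C-13) ends cis to the iodomethyl group, and up to half of the material would sit in the C-5 epimer that cannot close onto C-7.
- The enolate may alkylate on O-6 instead of C-7 in the second closure.
- The fully substituted ring may be oxidised by iodine at the benzylic positions, towards a quinone methide.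

The fallback uses known chemistry; it sets out from **3** and comes back at **11**. **3** is C-prenylated twice with 1-bromo-3-methylbut-2-ene in aqueous KOH (alkylative dearomatisation) to racemic 3,5-dihydroxy-6-methyl-4,6-bis(3-methylbut-2-en-1-yl)-2-(2-methylpropanoyl)cyclohexa-2,4-dien-1-one **F1**. Oxidative radical 5-exo/5-exo cyclisation with Mn(OAc)3·2H2O and Cu(OAc)2·H2O in AcOH gives the isopropenyl tricycle. The C-3 epimer with the isopropenyl group cis to C-8 is separated and resolved on a chiral stationary phase to give (1R,3S,5R,7S)-9-(1-hydroxy-2-methylpropylidene)-4,4,7-trimethyl-3-(prop-1-en-2-yl)tricyclo[5.3.1.0^{1,5}]undecane-8,10,11-trione **F2**. Lemieux–Johnson cleavage (OsO4 cat., NaIO4) of the isopropenyl group gives **11**.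

**Step 3.** The hindered, β-quaternary aldehyde may form its enamine slowly, so that hydration or self-condensation of the quinone methide wins and facial selectivity at C-3 is eroded. The fallback sets out from **3** and comes back at **9**, passing by steps 2 to 4. Mesityl oxide is treated with vinylmagnesium bromide and CuI, and the enolate is trapped with N,N-dimethylmethyleneiminium iodide to give 3-[(dimethylamino)methyl]-4,4-dimethylhex-5-en-2-one **F3**. Quaternisation with MeI and elimination with NaHCO3 give 4,4-dimethyl-3-methylidenehex-5-en-2-one **F4**. Acid-catalysed Friedel–Crafts-type conjugate addition of **3** (its only free ring carbon) to **F4** gives racemic 4,4-dimethyl-3-{[2,4,6-trihydroxy-3-methyl-5-(2-methylpropanoyl)phenyl]methyl}hex-5-en-2-one **F5**, which is resolved on a chiral stationary phase to **9**.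

**Step 4.** The Grignard reagent may enolise the hindered aldehyde (epimerisation at C-3) instead of adding, or hydride transfer from the crowded alkoxide may stall. The fallback sets out from **7** and comes back at **9**. Transfer dehydrogenation of the lactol (RuH2(PPh3)4 cat., 4-phenylbut-3-en-2-one as hydrogen acceptor, toluene, 80 °C) gives (3R)-5,7-dihydroxy-8-methyl-6-(2-methylpropanoyl)-3-(2-methylbut-3-en-2-yl)-3,4-dihydro-2H-chromen-2-one **F6**. Single addition of MeLi (4.2 equiv, THF, −78 °C) to the lactone gives, after work-up, **9**.

**Step 6.** O-allylation may persist, the β-triketone may undergo retro-Claisen cleavage once C-12 is quaternary, or facial selectivity at C-12 may be poor. The fallback sets out from **11** and comes back at **13**. O-alkylation with 3-chloro-3-methylbut-1-yne (K2CO3, KI, CuI cat., acetone) gives the 2-methylbut-3-yn-2-yl enol ether of 11 **F7**. Semi-hydrogenation (Pd on CaCO3 poisoned with Pb(OAc)2, quinoline, H2) gives the 2-methylbut-3-en-2-yl enol ether **F8**. Claisen rearrangement in toluene at 110 °C then delivers the prenyl group to C-12 from the ring oxygen and gives **13**.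

## Further compounds

F1 | step 5 | 3,5-dihydroxy-6-methyl-4,6-bis(3-methylbut-2-en-1-yl)-2-(2-methylpropanoyl)cyclohexa-2,4-dien-1-one (racemic) | CC(C)C(=O)C1=C(O)C(CC=C(C)C)=C(O)C(C)(CC=C(C)C)C1=O
F2 | step 5 | (1R,3S,5R,7S)-9-(1-hydroxy-2-methylpropylidene)-4,4,7-trimethyl-3-(prop-1-en-2-yl)tricyclo[5.3.1.0^{1,5}]undecane-8,10,11-trione | CC(=C)[C@@H]1C[C@]23C(=O)[C@](C)(C[C@@H]2C1(C)C)C(=O)C(=C(O)C(C)C)C3=O
F3 | step 3 | 3-[(dimethylamino)methyl]-4,4-dimethylhex-5-en-2-one (racemic) | CC(=O)C(CN(C)C)C(C)(C)C=C
F4 | step 3 | 4,4-dimethyl-3-methylidenehex-5-en-2-one | CC(=O)C(=C)C(C)(C)C=C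
F5 | step 3 | 4,4-dimethyl-3-{[2,4,6-trihydroxy-3-methyl-5-(2-methylpropanoyl)phenyl]methyl}hex-5-en-2-one (racemic) | CC(=O)C(Cc1c(O)c(C)c(O)c(C(=O)C(C)C)c1O)C(C)(C)C=C
F6 | step 4 | (3R)-5,7-dihydroxy-8-methyl-6-(2-methylpropanoyl)-3-(2-methylbut-3-en-2-yl)-3,4-dihydro-2H-chromen-2-one | O=C1Oc2c(C)c(O)c(C(=O)C(C)C)c(O)c2C[C@@H]1C(C)(C)C=C
F7 | step 6 | 2-methylbut-3-yn-2-yl enol ether of 11 (ether oxygen on C-11; core configured as in 11) | CC(=O)[C@@H]1C[C@]23C(=O)[C@](C)(C[C@@H]2C1(C)C)C(OC(C)(C)C#C)=C(C(=O)C(C)C)C3=O
F8 | step 6 | 2-methylbut-3-en-2-yl enol ether of 11 (ether oxygen on C-11; core configured as in 11) | CC(=O)[C@@H]1C[C@]23C(=O)[C@](C)(C[C@@H]2C1(C)C)C(OC(C)(C)C=C)=C(C(=O)C(C)C)C3=O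
A1 | alternative 1 | 3,5-dihydroxy-6-methyl-4,6-bis(3-methylbut-2-en-1-yl)-2-(2-methylpropanoyl)cyclohexa-2,4-dien-1-one (racemic) | CC(C)C(=O)C1=C(O)C(CC=C(C)C)=C(O)C(C)(CC=C(C)C)C1=O
A2 | alternative 1 | 9-(1-hydroxy-2-methylpropylidene)-4,4,7-trimethyl-3-(prop-1-en-2-yl)tricyclo[5.3.1.0^{1,5}]undecane-8,10,11-trione (racemic, both C-3 epimers) | CC(=C)C1CC23C(=O)C(C)(CC2C1(C)C)C(=O)C(=C(O)C(C)C)C3=O
A3 | alternative 2 | 7-acetyl-3,6,6-trimethyl-2-(trimethylsilyloxy)-cis-bicyclo[3.3.0]oct-2-ene (ring fusion and C-7 configured as C-5, C-9 and C-3 of the target) | CC(=O)[C@@H]1C[C@@H]2C(O[Si](C)(C)C)=C(C)C[C@@H]2C1(C)C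
A4 | alternative 2 | 3-acetyl-4,4,7-trimethyltricyclo[5.3.1.0^{1,5}]undecane-8,10,11-trione (configured as 11) | CC(=O)[C@@H]1C[C@]23C(=O)[C@](C)(C[C@@H]2C1(C)C)C(=O)CC3=O
A5 | alternative 3 | 6-acetoxy-3,5-dihydroxy-6-methyl-4-(2-methylpropanoyl)-2-[(2R)-2-acetyl-3,3-dimethylpent-4-en-1-yl]cyclohexa-2,4-dien-1-one (both epimers at the acetoxy carbon) | CC(=O)[C@H](CC1=C(O)C(C(=O)C(C)C)=C(O)C(C)(OC(C)=O)C1=O)C(C)(C)C=C
A6 | alternative 3 | bicyclo[2.2.2]octenone Diels–Alder adduct of A5 (new bonds C-5–C-9 and C-11–C-8; stereoisomer mixture) | CC(=O)C1CC23C(=O)C(C)(OC(C)=O)C(O)(CC2C1(C)C)C(C(=O)C(C)C)=C3O
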